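**Strategy.** Ring B of the target (C1, C2, C3, C4, C5, C9) is a cyclic triketide in which acyl carbons (C9, C2, C4) alternate with nucleophilic carbons (C1, C3, C5). Cutting C9–C5 and C2–C1 therefore opens both rings of the bicyclo[3.3.1]nonane at once and leaves one acyclic chain, 17, that carries a hindered aryl ester at C9, the benzoyl ketone at C5 and a dioxinone as a masked C2–C4 acylketene. In the key step two equivalents of base convert 17 into a C1=C9 ketene that is captured by C5 (ring A); the resulting C9/C1 enolate is then C-acylated by the thermally released acylketene (ring B). The only defined stereocenter of 17, C7, controls C5 and C1.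

Key step: step 10

Remarks.
- Labels C1–C9 are the bicyclo[3.3.1]nonane locants of the target: C1 prenyl bridgehead, C2 C=O, C3, C4 C–OH, C5 benzoyl bridgehead, C6 CH2, C7 CH(prenyl), C8 CMe2, C9 bridging C=O. Ring A is C1–C9–C5–C6–C7–C8 and ring B is C1–C2–C3–C4–C5–C9. The same labels are used for these carbons in the open-chain intermediates.
- Assumption: the target is one enol tautomer of a freely equilibrating 2,4-dione, so the route aims at the tautomeric mixture drawn as 21.
- The carbons that become C1 and C5 are carried as epimer mixtures from steps 7 and 9; both are deprotonated in step 10.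

Step 1
Reactants: 1 2,2,6-trimethyl-4H-1,3-dioxin-4-one
Product: 2 5-iodo-2,2,6-trimethyl-4H-1,3-dioxin-4-one
Conditions: N-iodosuccinimide, AcOH, 23 °C, dark
Reagents that add atoms: N-iodosuccinimide, O=C1CCC(=O)N1I
Why: Electrophilic iodination at the α-carbon of the vinylogous carbonate, the only nucleophilic carbon of 1 (α-halogenation of a β-alkoxy enoate).

Step 2
Reactants: 2 5-iodo-2,2,6-trimethyl-4H-1,3-dioxin-4-one; 3 1-bromo-3-methylbut-2-ene (prenyl bromide)
Product: 4 2,2,6-trimethyl-5-(3-methylbut-2-en-1-yl)-4H-1,3-dioxin-4-one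
Conditions: 3, Zn dust, LiCl, THF, 23 °C; then 2, Pd(OAc)2 (2 mol %), CPhos (4 mol %), THF, 23 °C
Reagents that add atoms: none
Why: Negishi cross-coupling of a vinyl iodide with an allylic zinc halide; the bulky biarylphosphine should steer reductive elimination to the unsubstituted allyl terminus, so that the linear prenyl group and not the reverse-prenyl isomer is delivered.

Step 3
Reactants: 5 3,3-dimethylglutaric anhydride; 6 (4S)-4-benzyl-1,3-oxazolidin-2-one
Product: 7 5-[(4S)-4-benzyl-2-oxo-1,3-oxazolidin-3-yl]-3,3-dimethyl-5-oxopentanoic acid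
Conditions: 6, n-butyllithium, THF, −78 °C; then 5, −78 → 0 °C; 1 M HCl
Reagents that add atoms: none
Why: N-acylation of the lithiated oxazolidinone by ring opening of the symmetrical cyclic anhydride gives the imide and the free acid in one operation; no stereocenter is formed.

Step 4
Reactants: 7 the imide acid; 8 2,6-di-tert-butyl-4-methylphenol
Product: 10 2,6-di-tert-butyl-4-methylphenyl 5-[(4S)-4-benzyl-2-oxo-1,3-oxazolidin-3-yl]-3,3-dimethyl-5-oxopentanoate, via acid chloride 9 (not isolated)
Conditions: (COCl)2, DMF (cat.), CH2Cl2, 0 → 23 °C; evaporate; then 8/n-butyllithium (THF, 0 °C), 0 → 23 °C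
Reagents that add atoms: none
Why: Esterification through the acyl chloride and the hindered lithium phenoxide; this aryl ester is chosen because it resists hydride, alkoxide and enolate attack in steps 5–9, yet can later leave from its own enolate to give a ketene.

Step 5
Reactants: 10 the aryl ester imide; 3 1-bromo-3-methylbut-2-ene
Product: 11 2,6-di-tert-butyl-4-methylphenyl (4S)-4-{[(4S)-4-benzyl-2-oxo-1,3-oxazolidin-3-yl]carbonyl}-3,3,7-trimethyloct-6-enoate
Conditions: NaN(SiMe3)2 (1.05 equiv), THF, −78 °C; then 3 (3 equiv), −78 → −40 °C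
Reagents that add atoms: none
Why: Evans asymmetric alkylation: the imide α-CH2 is the more acidic site, and its chelated (Z)-sodium enolate should be alkylated by the allylic bromide on the face opposite the benzyl group, which sets the future C7 (S in 11; R in the target only through a change of CIP priorities).

Step 6
Reactants: 11 the alkylated imide
Product: 12 2,6-di-tert-butyl-4-methylphenyl (4S)-4-(hydroxymethyl)-3,3,7-trimethyloct-6-enoate
Conditions: LiBH4, Et2O/THF, 0 °C
Reagents that add atoms: none
Why: Reductive cleavage of the N-acyloxazolidinone at the activated exocyclic carbonyl; the hindered aryl ester should neither be reduced nor lactonise with the new alcohol, and C7 is no longer α to a carbonyl after this step.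

Step 7
Reactants: 12 the hydroxy ester; 3 1-bromo-3-methylbut-2-ene
Product: 13 2,6-di-tert-butyl-4-methylphenyl (4S)-4-(hydroxymethyl)-3,3,7-trimethyl-2-(3-methylbut-2-en-1-yl)oct-6-enoate (both C2 epimers)
Conditions: LiN(i-Pr)2 (2.2 equiv), THF, −78 °C; then 3, DMPU, −78 → −45 °C; aq. NH4Cl
Reagents that add atoms: none
Why: Ester enolate alkylation of the alkoxide–enolate dianion: C-alkylation of the aryl ester enolate by the allylic bromide should outrun O-alkylation of the lithium alkoxide at low temperature; the new center (future C1) is planarised in step 10.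

Step 8
Reactants: 13 the diprenyl hydroxy ester; 4 the prenyl dioxinone
Product: 15 2,6-di-tert-butyl-4-methylphenyl (4S)-4-{2-[2,2-dimethyl-5-(3-methylbut-2-en-1-yl)-4-oxo-4H-1,3-dioxin-6-yl]ethyl}-3,3,7-trimethyl-2-(3-methylbut-2-en-1-yl)oct-6-enoate (both C2 epimers), via triflate 14 (not isolated)
Conditions: 13, Tf2O, 2,6-lutidine, CH2Cl2, −78 °C; separately 4, LiN(i-Pr)2, THF/DMPU, −78 °C; add cold 14, −78 → −30 °C
Reagents that add atoms: none
Why: γ-Alkylation of the lithium dienolate of a 6-methyl-1,3-dioxin-4-one (vinylogous enolate alkylation) forms C5–C6; a primary triflate is used because the electrophilic carbon is β-branched, and the α-position of the dienolate is blocked by the prenyl group.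

Step 9
Reactants: 15 the chain-extended dioxinone; 16 N-methoxy-N-methylbenzamide
Product: 17 2,6-di-tert-butyl-4-methylphenyl (4R)-4-{2-[2,2-dimethyl-5-(3-methylbut-2-en-1-yl)-4-oxo-4H-1,3-dioxin-6-yl]-3-oxo-3-phenylpropyl}-3,3,7-trimethyl-2-(3-methylbut-2-en-1-yl)oct-6-enoate (epimers at C2 and at the benzoyl-bearing carbon)
Conditions: LiN(i-Pr)2 (1.2 equiv), THF, −78 °C; then 16, −78 → −20 °C; aq. NH4Cl
Reagents that add atoms: none
Why: γ-Acylation of the dioxinone dienolate by a Weinreb amide (vinylogous Claisen-type acylation); the chelated tetrahedral adduct persists until work-up, so the more acidic product cannot quench the dienolate, and the hindered aryl ester is inert to the dienolate.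

Step 10
Reactants: 17 the acyclic benzoyl dioxinone aryl ester
Product: 21 (1R,5S,7R)-5-benzoyl-4-hydroxy-8,8-dimethyl-1,3,7-tris(3-methylbut-2-en-1-yl)bicyclo[3.3.1]non-3-ene-2,9-dione (the target), via ketene 18 (not isolated), via monocyclic ketone 19 (not isolated), via acylketene 20 (not isolated)
Conditions: lithium 2,2,6,6-tetramethylpiperidide (2.3 equiv), THF/PhMe, −78 → 23 °C; then 100 °C (sealed tube); aq. HCl to pH 3
Reagents that add atoms: none
Why: The first equivalent of base gives the benzoyl-stabilised carbanion at C5 and the second deprotonates C1 of the hindered aryl ester, whose enolate expels the aryloxide on warming to give ketene 18; C5 adds to the ketene carbon C9 and leaves the C9 enolate directed only toward C1 (19), because C5 is now quaternary. Heating then releases acylketene 20 by retro-[4+2] loss of acetone from the dioxinone and C1 of the enolate adds to its central carbon C2; the closest known types are the ester enolate → ketene → regiodefined ketone enolate sequence of hindered aryl esters, C-acylation of stabilised carbanions by ketenes, and the second ring closure of the Effenberger annulation, which C-acylates a cyclohexanone enol derivative with a pendant β-ketoacyl unit to the same bicyclo[3.3.1]nonane-2,4,9-trione. Ring A closes 6-exo-dig on the ketene C=O with the former ketene C=C ending endocyclic as the enolate, and ring B closes 6-exo-dig on the acylketene C=O, driven by formation of the C2–C3–C4 diketonate. C5 is set in the first closure, where the C7 prenyl should sit equatorial in the half-chair and lithium bridging the benzoyl enolate oxygen and the ketene oxygen should hold the benzoyl pseudo-equatorial, so that the dioxinone arm ends axial and trans to the C7 prenyl; C1 is then fixed by the bridge, since only the enolate face syn to the axial arm can be reached. The step needs C- over O-acylation twice and this facial selectivity at C5: O-closure in the first stage would be eight-membered, O-acylation by the acylketene should be reversible through the enol β-ketoester whereas C-acylation is not, and a C5 epimer could at worst give the separable 1,5-diepimer.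

**Compound list**

1 | 2,2,6-trimethyl-4H-1,3-dioxin-4-one | CC1=CC(=O)OC(C)(C)O1 | starting material
2 | 5-iodo-2,2,6-trimethyl-4H-1,3-dioxin-4-one | CC1=C(I)C(=O)OC(C)(C)O1 | intermediate
3 | 1-bromo-3-methylbut-2-ene (prenyl bromide) | CC(C)=CCBr | starting material
4 | 2,2,6-trimethyl-5-(3-methylbut-2-en-1-yl)-4H-1,3-dioxin-4-one | CC1=C(CC=C(C)C)C(=O)OC(C)(C)O1 | intermediate
5 | 3,3-dimethylglutaric anhydride (4,4-dimethyloxane-2,6-dione) | CC1(C)CC(=O)OC(=O)C1 | starting material
6 | (4S)-4-benzyl-1,3-oxazolidin-2-one | O=C1OC[C@H](Cc2ccccc2)N1 | starting material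
7 | 5-[(4S)-4-benzyl-2-oxo-1,3-oxazolidin-3-yl]-3,3-dimethyl-5-oxopentanoic acid | O=C(O)CC(C)(C)CC(=O)N1C(=O)OC[C@@H]1Cc1ccccc1 | intermediate
8 | 2,6-di-tert-butyl-4-methylphenol | Cc1cc(C(C)(C)C)c(O)c(C(C)(C)C)c1 | starting material
9 | 5-[(4S)-4-benzyl-2-oxo-1,3-oxazolidin-3-yl]-3,3-dimethyl-5-oxopentanoyl chloride | O=C(Cl)CC(C)(C)CC(=O)N1C(=O)OC[C@@H]1Cc1ccccc1 | intermediate
10 | 2,6-di-tert-butyl-4-methylphenyl 5-[(4S)-4-benzyl-2-oxo-1,3-oxazolidin-3-yl]-3,3-dimethyl-5-oxopentanoate | Cc1cc(C(C)(C)C)c(OC(=O)CC(C)(C)CC(=O)N2C(=O)OC[C@@H]2Cc2ccccc2)c(C(C)(C)C)c1 | intermediate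
11 | 2,6-di-tert-butyl-4-methylphenyl (4S)-4-{[(4S)-4-benzyl-2-oxo-1,3-oxazolidin-3-yl]carbonyl}-3,3,7-trimethyloct-6-enoate | Cc1cc(C(C)(C)C)c(OC(=O)CC(C)(C)[C@H](CC=C(C)C)C(=O)N2C(=O)OC[C@@H]2Cc2ccccc2)c(C(C)(C)C)c1 | intermediate
12 | 2,6-di-tert-butyl-4-methylphenyl (4S)-4-(hydroxymethyl)-3,3,7-trimethyloct-6-enoate | Cc1cc(C(C)(C)C)c(OC(=O)CC(C)(C)[C@H](CC=C(C)C)CO)c(C(C)(C)C)c1 | intermediate
13 | 2,6-di-tert-butyl-4-methylphenyl (4S)-4-(hydroxymethyl)-3,3,7-trimethyl-2-(3-methylbut-2-en-1-yl)oct-6-enoate, both C2 epimers | Cc1cc(C(C)(C)C)c(OC(=O)C(CC=C(C)C)C(C)(C)[C@H](CC=C(C)C)CO)c(C(C)(C)C)c1 | intermediate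
14 | trifluoromethanesulfonate of 13, (4S) | Cc1cc(C(C)(C)C)c(OC(=O)C(CC=C(C)C)C(C)(C)[C@H](CC=C(C)C)COS(=O)(=O)C(F)(F)F)c(C(C)(C)C)c1 | intermediate
15 | 2,6-di-tert-butyl-4-methylphenyl (4S)-4-{2-[2,2-dimethyl-5-(3-methylbut-2-en-1-yl)-4-oxo-4H-1,3-dioxin-6-yl]ethyl}-3,3,7-trimethyl-2-(3-methylbut-2-en-1-yl)oct-6-enoate, both C2 epimers | Cc1cc(C(C)(C)C)c(OC(=O)C(CC=C(C)C)C(C)(C)[C@H](CC=C(C)C)CCC2=C(CC=C(C)C)C(=O)OC(C)(C)O2)c(C(C)(C)C)c1 | intermediate
16 | N-methoxy-N-methylbenzamide | CON(C)C(=O)c1ccccc1 | starting material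
17 | 2,6-di-tert-butyl-4-methylphenyl (4R)-4-{2-[2,2-dimethyl-5-(3-methylbut-2-en-1-yl)-4-oxo-4H-1,3-dioxin-6-yl]-3-oxo-3-phenylpropyl}-3,3,7-trimethyl-2-(3-methylbut-2-en-1-yl)oct-6-enoate, epimers at C2 and at the benzoyl-bearing carbon | Cc1cc(C(C)(C)C)c(OC(=O)C(CC=C(C)C)C(C)(C)[C@H](CC=C(C)C)CC(C(=O)c2ccccc2)C2=C(CC=C(C)C)C(=O)OC(C)(C)O2)c(C(C)(C)C)c1 | intermediate
18 | C1=C9 ketene formed from 17 by loss of the aryloxide (in the flask the lithium enolate at the benzoyl carbon; drawn neutral) | O=C=C(CC=C(C)C)C(C)(C)[C@H](CC=C(C)C)CC(C(=O)c1ccccc1)C1=C(CC=C(C)C)C(=O)OC(C)(C)O1 | intermediate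
19 | 6-[1-benzoyl-4,4-dimethyl-3,5-bis(3-methylbut-2-en-1-yl)-2-oxocyclohexyl]-2,2-dimethyl-5-(3-methylbut-2-en-1-yl)-4H-1,3-dioxin-4-one, dioxinone trans and benzoyl cis to the prenyl at ring position 5 (in the flask the C9/C1 lithium enolate; drawn as the ketone) | O=C1OC(C)(C)OC(=C1CC=C(C)C)[C@]2(C(=O)c3ccccc3)C[C@@H](CC=C(C)C)C(C)(C)C(CC=C(C)C)C2=O | intermediate
20 | acylketene formed from 19 by loss of acetone: 3-[1-benzoyl-4,4-dimethyl-3,5-bis(3-methylbut-2-en-1-yl)-2-oxocyclohexyl]-2-(3-methylbut-2-en-1-yl)-3-oxoprop-1-en-1-one (in the flask the C9/C1 lithium enolate) | O=C=C(CC=C(C)C)C(=O)[C@]1(C(=O)c2ccccc2)C[C@@H](CC=C(C)C)C(C)(C)C(CC=C(C)C)C1=O | intermediate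
21 | (1R,5S,7R)-5-benzoyl-4-hydroxy-8,8-dimethyl-1,3,7-tris(3-methylbut-2-en-1-yl)bicyclo[3.3.1]non-3-ene-2,9-dione; C7 prenyl on the face of ring A opposite to the C2–C3–C4 bridge | CC(C)=CCC1=C(O)[C@]2(C(=O)c3ccccc3)C[C@@H](CC=C(C)C)C(C)(C)[C@](CC=C(C)C)(C1=O)C2=O | target

**Step count.** Ten steps in total; the longest linear sequence is eight steps (steps 3–10, from 3,3-dimethylglutaric anhydride), with steps 1–2 as a two-step side branch to dioxinone 4.

**Steps most likely to fail**

Step 10. Three processes may go wrong. The second deprotonation at the hindered C1–H may be incomplete, so that the ketene never forms. The facial selectivity at C5 during closure of ring A may be poor, which would be carried into the 1,5-diepimer. O-acylation may compete with C-acylation at the acylketene stage. The fallback sets out from 13 and returns at 21; it changes the order of bond formation so that C5 can equilibrate before it becomes quaternary and ring B is closed by a classical annulation. Alcohol 13 is converted (I2, PPh3, imidazole) into the primary iodide F1, which alkylates the lithium enolate of acetophenone (THF/DMPU) to give the aryl ketone F2. Lithium diisopropylamide (for the ketone) followed by sec-butyllithium (for the ester C–H, tolerated here because no dioxinone is present) closes ring A through the same aryl ester enolate → ketene pathway and gives the enolised 2-benzoylcyclohexanone F3, with C5 under thermodynamic control. Commercial diethyl prenylmalonate is saponified to prenylmalonic acid F4 and converted with oxalyl chloride into prenylmalonyl dichloride F5. Effenberger annulation of F3 with F5 (CH2Cl2, −20 → 23 °C; then aq. KOH, BnEt3NCl) should form C4–C5 by axial C-acylation trans to the equatorial C7 prenyl and then C2–C1, giving 21 directly.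

Step 8. Substitution at the β-branched carbon may be sluggish. Triflate 14 may be lost by cation–olefin cyclisation or elimination before it is captured. The dienolate may react at its α- instead of its γ-carbon. The fallback sets out from 13 and 4 and returns at 17, so it also replaces step 9; C5–C6 is made by condensation at an aldehyde carbon instead of by substitution. Alcohol 13 is oxidised with Dess–Martin periodinane to the aldehyde F6. Separately the lithium dienolate of 4 is acylated with 16 to give the keto-dioxinone F7. Knoevenagel condensation of F6 with F7 (TiCl4, pyridine, THF, 0 °C, non-enolising for the α-stereocenter of F6) gives the alkylidene F8, and conjugate reduction of its doubly activated C=C with Hantzsch ester gives 17.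

Step 9. Acylation of the secondary dienolate may stall, proton transfer may return starting material, or acylation may occur at oxygen. The fallback sets out from 15 and returns at 17; the benzoyl group is introduced at the alcohol oxidation level. Vinylogous aldol addition of the lithium dienolate of 15 to benzaldehyde (THF, −78 °C) gives the benzylic alcohol F9 as a diastereomer mixture, and oxidation with Dess–Martin periodinane gives 17.

**Further compounds**

F1 | step 10 | 2,6-di-tert-butyl-4-methylphenyl (4S)-4-(iodomethyl)-3,3,7-trimethyl-2-(3-methylbut-2-en-1-yl)oct-6-enoate | Cc1cc(C(C)(C)C)c(OC(=O)C(CC=C(C)C)C(C)(C)[C@H](CC=C(C)C)CI)c(C(C)(C)C)c1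
F2 | step 10 | 2,6-di-tert-butyl-4-methylphenyl (4S)-3,3,7-trimethyl-2-(3-methylbut-2-en-1-yl)-4-(3-oxo-3-phenylpropyl)oct-6-enoate | Cc1cc(C(C)(C)C)c(OC(=O)C(CC=C(C)C)C(C)(C)[C@H](CC=C(C)C)CCC(=O)c2ccccc2)c(C(C)(C)C)c1
F3 | step 10 | 2-benzoyl-5,5-dimethyl-4,6-bis(3-methylbut-2-en-1-yl)cyclohexan-1-one, C4 configured as C7 of the target, C2 and C6 epimerisable | O=C(c1ccccc1)C1C[C@@H](CC=C(C)C)C(C)(C)C(CC=C(C)C)C1=O
F4 | step 10 | 2-(3-methylbut-2-en-1-yl)propanedioic acid | CC(C)=CCC(C(=O)O)C(=O)O
F5 | step 10 | 2-(3-methylbut-2-en-1-yl)propanedioyl dichloride | CC(C)=CCC(C(=O)Cl)C(=O)Cl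
F6 | step 8 | 2,6-di-tert-butyl-4-methylphenyl (4S)-4-formyl-3,3,7-trimethyl-2-(3-methylbut-2-en-1-yl)oct-6-enoate | Cc1cc(C(C)(C)C)c(OC(=O)C(CC=C(C)C)C(C)(C)[C@H](CC=C(C)C)C=O)c(C(C)(C)C)c1
F7 | step 8 | 2,2-dimethyl-5-(3-methylbut-2-en-1-yl)-6-(2-oxo-2-phenylethyl)-4H-1,3-dioxin-4-one | O=C(CC1=C(CC=C(C)C)C(=O)OC(C)(C)O1)c1ccccc1
F8 | step 8 | Knoevenagel alkylidene of F6 and F7 (C5=C6 alkene, either geometry) | Cc1cc(C(C)(C)C)c(OC(=O)C(CC=C(C)C)C(C)(C)[C@H](CC=C(C)C)C=C(C(=O)c2ccccc2)C2=C(CC=C(C)C)C(=O)OC(C)(C)O2)c(C(C)(C)C)c1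
F9 | step 9 | vinylogous aldol adduct of 15 and benzaldehyde (secondary benzylic alcohol, diastereomer mixture) | Cc1cc(C(C)(C)C)c(OC(=O)C(CC=C(C)C)C(C)(C)[C@H](CC=C(C)C)CC(C(O)c2ccccc2)C2=C(CC=C(C)C)C(=O)OC(C)(C)O2)c(C(C)(C)C)c1
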